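**Retrosynthetic overview**
1. Numbering: ring C1 (quaternary C–OH carrying C7H2OBz), C2 (C=O), C3=C4, C5 (CHOH), C6 (CHOBz). The C3=C4 bond (Saegusa–Ito oxidation; only C3 can enolise because C1 is quaternary) and the two free hydroxyls (desilylation) are unveiled last from the saturated α-ketol.
2. Key disconnection, ring bond C1–C2: the six-membered ring C1–C6 contains a tertiary α-ketol, C1(OH)–C2(=O), which is the retron of an intramolecular crossed benzoin reaction. The ring therefore opens to an acyclic 1,6-keto-aldehyde (aldehyde = C2, ketone = C1).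
3. That chain is cut at C5–C6 by a syn-aldol into 1,3-dibenzoyloxyacetone (C7–C1–C6, both benzoates already in place) and pent-4-enal (C5, C4, C3, C2, plus one carbon lost on ozonolysis).
4. Ring order: the two phenyl rings are bought with benzoyl chloride; the carbocycle C1–C6 is the only ring built and is closed last, in the benzoin step.

Key step: step 5

Remark (assumption): commercial dihydroxyacetone is the crystalline dimer, which reverts to the monomer under the acylation conditions; it is written as the monomer 1.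

**Step 1**
Reactants: 1 1,3-dihydroxyacetone; 2 benzoyl chloride
Product: 3 2-oxopropane-1,3-diyl dibenzoate (1,3-dibenzoyloxyacetone)
Conditions: BzCl (2.2 equiv), pyridine, CH2Cl2, 0 → 23 °C
Reagents that add atoms: benzoyl chloride, O=C(Cl)c1ccccc1
Why: Schotten–Baumann-type O-acylation of the two primary hydroxyls with pyridine as base and acyl-transfer catalyst; no stereocentre is involved.

**Step 2**
Reactants: 3 2-oxopropane-1,3-diyl dibenzoate; 4 pent-4-enal
Product: 6 (3S,4R)-4-hydroxy-2-oxooct-7-ene-1,3-diyl dibenzoate, via Z-enamine 5 (not isolated)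
Conditions: O-tert-butyl-D-threonine (20 mol%), 5-methyl-1H-tetrazole (10 mol%), 3 (3 equiv), 4 added slowly, N-methylpyrrolidinone (3 vol% H2O), 4 °C
Reagents that add atoms: none
Why: Primary-amino-acid enamine catalysis (direct syn-aldol of an O-protected dihydroxyacetone): the N–H···O-bonded Z-enamine 5 attacks the aldehyde held by the catalyst carboxylic acid, which should set C3 and C4 (target C6 and C5) together as the syn (threo) pair, and the D-configured catalyst is expected to give the (3S,4R) enantiomer (fructose-aldolase sense).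

**Step 3**
Reactants: 6 (3S,4R)-4-hydroxy-2-oxooct-7-ene-1,3-diyl dibenzoate
Product: 7 (3S,4R)-4-[(tert-butyldimethylsilyl)oxy]-2-oxooct-7-ene-1,3-diyl dibenzoate
Conditions: TBSOTf (1.2 equiv), 2,6-lutidine (2 equiv), CH2Cl2, −78 °C
Reagents that add atoms: tert-butyldimethylsilyl trifluoromethanesulfonate, CC(C)(C)[Si](C)(C)OS(=O)(=O)C(F)(F)F
Why: Silylation of the secondary alcohol with a silyl triflate and a hindered pyridine base at low temperature should outrun 1,2-benzoyl migration and retro-aldol and touches no stereocentre.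

**Step 4**
Reactants: 7 (3S,4R)-4-[(tert-butyldimethylsilyl)oxy]-2-oxooct-7-ene-1,3-diyl dibenzoate
Product: 9 (3S,4R)-4-[(tert-butyldimethylsilyl)oxy]-2,7-dioxoheptane-1,3-diyl dibenzoate, via ozonide 8 (not isolated)
Conditions: O3, CH2Cl2, −78 °C; then PPh3 (1.2 equiv), −78 → 23 °C; used at once
Reagents that add atoms: ozone, [O-][O+]=O
Why: Ozonolysis of the terminal alkene with reductive work-up unmasks the aldehyde (future C2) under neutral conditions that leave the benzoates, the silyl ether and both stereocentres untouched.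

**Step 5**
Reactants: 9 (3S,4R)-4-[(tert-butyldimethylsilyl)oxy]-2,7-dioxoheptane-1,3-diyl dibenzoate
Product: 11 [(1R,2S,3R)-2-(benzoyloxy)-3-[(tert-butyldimethylsilyl)oxy]-1-hydroxy-6-oxocyclohexyl]methyl benzoate, via carbene–aldehyde enaminol 10 (not isolated)
Conditions: (5aR,10bS)-2-(pentafluorophenyl)-5a,10b-dihydro-4H,6H-indeno[2,1-b][1,2,4]triazolo[4,3-d][1,4]oxazin-2-ium tetrafluoroborate (10 mol%), iPr2NEt (10 mol%), toluene (0.02 M), 23 °C
Reagents that add atoms: none
Why: The carbene adds to the aldehyde (future C2) to give the enaminol 10, an acyl-anion equivalent, which attacks the ketone carbon (future C1) while its OH proton passes to the ketone oxygen; loss of the carbene then releases the α-ketol and the catalyst. The closest known reaction type is the carbene-catalysed intramolecular crossed aldehyde–ketone benzoin reaction that gives six-membered tertiary α-ketols. The ring (C1–C6) closes by a 6-exo-trig attack that forms the C1–C2 bond. The new quaternary centre C1 is controlled by a chair transition state in which the C6 benzoate and the C5 silyl ether are equatorial, the C6–O bond lies anti to the incoming nucleophile, the ketone oxygen is hydrogen-bonded to the enol OH and the bulky azolium lies anti to the CH2OBz arm, so that the Si face of the ketone (O > C6 > C7) is attacked and C1–OH ends trans to the C6 benzoate and cis to the C5 oxygen; the chiral triazolium is expected to reinforce this face. The step needs chemoselectivity (one donor, one acceptor) and freedom from base-induced aldol closure, β-elimination and C6 epimerisation: the substrate secures the first because only the aldehyde can form the enaminol and the ketone is the only electrophile six atoms away, and the acidic N-C6F5 triazolium with a catalytic weak amine base secures the second. Once C1 is quaternary, the ketol has no epimerisable centre next to the carbonyl.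

**Step 6**
Reactants: 11 [(1R,2S,3R)-2-(benzoyloxy)-3-[(tert-butyldimethylsilyl)oxy]-1-hydroxy-6-oxocyclohexyl]methyl benzoate
Product: 13 [(1R,5R,6S)-6-(benzoyloxy)-5-[(tert-butyldimethylsilyl)oxy]-2-oxo-1-[(trimethylsilyl)oxy]cyclohex-3-en-1-yl]methyl benzoate, via bis-silyl enol ether 12 (not isolated)
Conditions: TMSOTf (2.5 equiv), Et3N (3 equiv), CH2Cl2, 0 °C; solvent exchange; Pd(OAc)2 (1.1 equiv), MeCN, 23 °C
Reagents that add atoms: trimethylsilyl trifluoromethanesulfonate, C[Si](C)(C)OS(=O)(=O)C(F)(F)F
Why: Saegusa–Ito oxidation: the ketone can enolise only towards C3 because C1 is quaternary, so silylation should give the single silyl enol ether 12 (the tertiary OH is silylated as well) and Pd(II) β-hydride elimination then places the double bond at C3=C4 without affecting any stereocentre.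

**Step 7**
Reactants: 13 [(1R,5R,6S)-6-(benzoyloxy)-5-[(tert-butyldimethylsilyl)oxy]-2-oxo-1-[(trimethylsilyl)oxy]cyclohex-3-en-1-yl]methyl benzoate
Product: 14 [(1R,5R,6S)-6-(benzoyloxy)-1,5-dihydroxy-2-oxocyclohex-3-en-1-yl]methyl benzoate (target)
Conditions: HF·pyridine, THF, 0 → 23 °C
Reagents that add atoms: none
Why: Fluoride cleavage of both silyl ethers under mildly acidic conditions should avoid base-induced benzoyl migration between O6 and O5 and leave the γ-hydroxy enone intact.

**Compound list**
1 | 1,3-dihydroxyacetone (1,3-dihydroxypropan-2-one) | OCC(=O)CO | starting material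
2 | benzoyl chloride | O=C(Cl)c1ccccc1 | starting material
3 | 2-oxopropane-1,3-diyl dibenzoate | O=C(COC(=O)c1ccccc1)COC(=O)c1ccccc1 | intermediate
4 | pent-4-enal | C=CCCC=O | starting material
5 | Z-enamine of 3, (2R,3S)-2-{[(Z)-1,3-bis(benzoyloxy)prop-1-en-2-yl]amino}-3-tert-butoxybutanoic acid (not isolated) | O=C(OC/C(N[C@@H](C(=O)O)[C@H](C)OC(C)(C)C)=C/OC(=O)c1ccccc1)c1ccccc1 | intermediate
6 | (3S,4R)-4-hydroxy-2-oxooct-7-ene-1,3-diyl dibenzoate | C=CCC[C@@H](O)[C@@H](C(=O)COC(=O)c1ccccc1)OC(=O)c1ccccc1 | intermediate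
7 | (3S,4R)-4-[(tert-butyldimethylsilyl)oxy]-2-oxooct-7-ene-1,3-diyl dibenzoate | C=CCC[C@@H](O[Si](C)(C)C(C)(C)C)[C@@H](C(=O)COC(=O)c1ccccc1)OC(=O)c1ccccc1 | intermediate
8 | ozonide of 7, (3S,4R)-4-[(tert-butyldimethylsilyl)oxy]-2-oxo-6-(1,2,4-trioxolan-3-yl)hexane-1,3-diyl dibenzoate, both epimers at the trioxolane carbon (not isolated) | C1(CC[C@@H](O[Si](C)(C)C(C)(C)C)[C@@H](C(=O)COC(=O)c2ccccc2)OC(=O)c2ccccc2)OCOO1 | intermediate
9 | (3S,4R)-4-[(tert-butyldimethylsilyl)oxy]-2,7-dioxoheptane-1,3-diyl dibenzoate | O=CCC[C@@H](O[Si](C)(C)C(C)(C)C)[C@@H](C(=O)COC(=O)c1ccccc1)OC(=O)c1ccccc1 | intermediate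
10 | carbene–aldehyde enaminol, (3S,4R)-4-[(tert-butyldimethylsilyl)oxy]-7-hydroxy-2-oxo-7-[(5aR,10bS)-2-(pentafluorophenyl)-5a,10b-dihydro-4H,6H-indeno[2,1-b][1,2,4]triazolo[4,3-d][1,4]oxazin-1(2H)-ylidene]heptane-1,3-diyl dibenzoate (not isolated) | OC(=C1N(c2c(F)c(F)c(F)c(F)c2F)N=C2CO[C@@H]3Cc4ccccc4[C@@H]3N12)CC[C@@H](O[Si](C)(C)C(C)(C)C)[C@@H](C(=O)COC(=O)c5ccccc5)OC(=O)c5ccccc5 | intermediate
11 | [(1R,2S,3R)-2-(benzoyloxy)-3-[(tert-butyldimethylsilyl)oxy]-1-hydroxy-6-oxocyclohexyl]methyl benzoate | O=C(OC[C@]1(O)C(=O)CC[C@@H](O[Si](C)(C)C(C)(C)C)[C@@H]1OC(=O)c1ccccc1)c1ccccc1 | intermediate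
12 | [(1R,5R,6S)-6-(benzoyloxy)-5-[(tert-butyldimethylsilyl)oxy]-1,2-bis[(trimethylsilyl)oxy]cyclohex-2-en-1-yl]methyl benzoate (not isolated) | O=C(OC[C@]1(O[Si](C)(C)C)C(O[Si](C)(C)C)=CC[C@@H](O[Si](C)(C)C(C)(C)C)[C@@H]1OC(=O)c1ccccc1)c1ccccc1 | intermediate
13 | [(1R,5R,6S)-6-(benzoyloxy)-5-[(tert-butyldimethylsilyl)oxy]-2-oxo-1-[(trimethylsilyl)oxy]cyclohex-3-en-1-yl]methyl benzoate | O=C(OC[C@]1(O[Si](C)(C)C)C(=O)C=C[C@@H](O[Si](C)(C)C(C)(C)C)[C@@H]1OC(=O)c1ccccc1)c1ccccc1 | intermediate
14 | [(1R,5R,6S)-6-(benzoyloxy)-1,5-dihydroxy-2-oxocyclohex-3-en-1-yl]methyl benzoate | O=C(OC[C@]1(O)C(=O)C=C[C@@H](O)[C@@H]1OC(=O)c1ccccc1)c1ccccc1 | target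

**Totals**
Total step count: 7. Longest linear sequence: 7 steps (1 → 3 → 6 → 7 → 9 → 11 → 13 → 14).

**Steps most likely to fail**

Step 5 (key step). What may go wrong: poor facial selectivity at the ketone (the C1 epimer forming), base-induced intramolecular aldol closure or epimerisation at C6 of the α-benzoyloxy ketone, or benzoyl transfer promoted by the carbene. The catalyst antipode is the first variable. The fallback closes the same C1–C2 bond reductively, without base, and sets out from 9. Tributyltin hydride and AIBN in benzene at 80 °C (radical pinacol cyclisation through an O-stannyl ketyl of the aldehyde) should give the tin-bridged cis-diol, with the new C1–OH expected anti to the neighbouring benzoate: [(1S,2S,3R,6S)-2-(benzoyloxy)-3-[(tert-butyldimethylsilyl)oxy]-1,6-dihydroxycyclohexyl]methyl benzoate F1. Parikh–Doering oxidation (SO3·pyridine, DMSO, iPr2NEt, CH2Cl2, 0 °C) of its secondary hydroxyl, with the tertiary one inert, then returns to the route at 11.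

Step 2. What may go wrong: slow enamine formation from the diacylated ketone, self-condensation of the linear aldehyde, erosion of syn- and enantioselectivity, or 1,2-benzoyl migration in the product. The fallback replaces amine catalysis by an aldolase and sets out from 1 and 4. Compound 1 is phosphorylated in situ (glycerol kinase, ATP regenerated with acetyl phosphate and acetate kinase, pH 7.5) to dihydroxyacetone phosphate F2. Rabbit-muscle fructose-1,6-bisphosphate aldolase is expected to add F2 to 4 with its fixed D-threo sense, giving (3S,4R)-3,4-dihydroxy-2-oxooct-7-en-1-yl dihydrogen phosphate F3. Acid phosphatase (pH 4.8) releases (3S,4R)-1,3,4-trihydroxyoct-7-en-2-one F4. Benzoylation with 2 (2.05 equiv, 2,4,6-collidine, CH2Cl2, −40 °C) should take the primary hydroxyl and the more acidic, ketone-flanked C3 hydroxyl before the hindered C4 hydroxyl, and returns to the route at 6. This trades the stereochemical risk for a regiochemical one in the acylation.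

Step 6. What may go wrong: incomplete dehydrogenation, hydrolysis of the silyl enol ether back to the ketone, or elimination of the C5 silyloxy group from the enone. The fallback replaces the palladium oxidation by selenoxide elimination and sets out from 12. Phenylselenenyl chloride (CH2Cl2, −78 °C) should give [(1R,2S,3R)-2-(benzoyloxy)-3-[(tert-butyldimethylsilyl)oxy]-6-oxo-5-(phenylselanyl)-1-[(trimethylsilyl)oxy]cyclohexyl]methyl benzoate F5 (both epimers at the selenium-bearing carbon, target C3). Oxidation (H2O2, pyridine, CH2Cl2, 0 °C) and syn-elimination of the selenoxide, which can only proceed towards C4, then returns to the route at 13.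

**Further compounds**
F1 | step 5 | [(1S,2S,3R,6S)-2-(benzoyloxy)-3-[(tert-butyldimethylsilyl)oxy]-1,6-dihydroxycyclohexyl]methyl benzoate | O=C(OC[C@]1(O)[C@@H](O)CC[C@@H](O[Si](C)(C)C(C)(C)C)[C@@H]1OC(=O)c1ccccc1)c1ccccc1
F2 | step 2 | dihydroxyacetone phosphate | O=C(CO)COP(=O)(O)O
F3 | step 2 | (3S,4R)-3,4-dihydroxy-2-oxooct-7-en-1-yl dihydrogen phosphate | C=CCC[C@@H](O)[C@H](O)C(=O)COP(=O)(O)O
F4 | step 2 | (3S,4R)-1,3,4-trihydroxyoct-7-en-2-one | C=CCC[C@@H](O)[C@H](O)C(=O)CO
F5 | step 6 | [(1R,2S,3R)-2-(benzoyloxy)-3-[(tert-butyldimethylsilyl)oxy]-6-oxo-5-(phenylselanyl)-1-[(trimethylsilyl)oxy]cyclohexyl]methyl benzoate (both epimers at the selenium-bearing carbon) | O=C(OC[C@]1(O[Si](C)(C)C)C(=O)C([Se]c2ccccc2)C[C@@H](O[Si](C)(C)C(C)(C)C)[C@@H]1OC(=O)c1ccccc1)c1ccccc1
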